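Both para-oxygenated benzene rings of the coumaroyl units are built late instead of bought. Each arene is disconnected into a 5-substituted 2-pyrone, whose C3, C4, C5 and C6 become arene C3, C2, C1 and C6 (C5 carries the acrylamide), and the two alkene carbons of 1,1-dimethoxyethene, which become C5 and the oxygen-bearing C4. One operation, a twofold inverse-demand Diels–Alder reaction followed by loss of carbon dioxide and methanol, closes both anisole rings and forms four C–C bonds on the finished spermidine diamide. Its precursor is N4-Boc-spermidine acylated at N1 and N8 with (E)-3-(2-oxo-2H-pyran-5-yl)acryloyl groups, made by a double Heck reaction; BBr3 then unmasks phenols and amine.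

Key step: step 5

Assumption: the two ends of the spermidine chain react independently, so species in which only one end has reacted are not numbered, and intermediates that are not isolated are drawn at the stage where both ends have reached the same point.

Step 1
Reactants: 1 spermidine
Product: 3 N4-Boc-N1,N8-bis(trifluoroacetyl)spermidine, via N1,N8-bis(trifluoroacetyl)spermidine 2 (not isolated)
Conditions: CF3CO2Et (2.05 equiv), MeOH, −78 → 0 °C; then Boc2O (1.2 equiv), 0 °C → rt
Reagents that add atoms: ethyl trifluoroacetate, CCOC(=O)C(F)(F)F; di-tert-butyl dicarbonate, CC(C)(C)OC(=O)OC(=O)OC(C)(C)C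
Why: Chemoselective aminolysis of an activated ester, in which ethyl trifluoroacetate acylates the two unhindered primary amines much faster than the secondary N4, leaves N4 as the only amine free to form the carbamate with Boc2O (carbamate protection).

Step 2
Reactants: 3 N4-Boc-N1,N8-bis(trifluoroacetyl)spermidine
Product: 4 N4-Boc-spermidine (tert-butyl (4-aminobutyl)(3-aminopropyl)carbamate)
Conditions: NaOH (1 M aq, 4 equiv), MeOH, rt
Reagents that add atoms: none
Why: Base hydrolysis of the electron-poor trifluoroacetamides is fast at room temperature while the tert-butyl carbamate is inert to hydroxide, so only the two primary amines should be set free.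

Step 3
Reactants: 4 N4-Boc-spermidine; 5 acryloyl chloride
Product: 6 N4-Boc-N1,N8-bis(acryloyl)spermidine
Conditions: 5 (2.3 equiv), sat. aq NaHCO3, CH2Cl2, 0 °C
Reagents that add atoms: none
Why: Schotten–Baumann N-acylation, in which the primary amines react with the acid chloride at 0 °C much faster than they can add in a conjugate sense to the acrylamide already formed, while N4 stays blocked as the carbamate.

Step 4
Reactants: 6 N4-Boc-N1,N8-bis(acryloyl)spermidine; 7 5-bromo-2H-pyran-2-one
Product: 8 N4-Boc-N1,N8-bis[(E)-3-(2-oxo-2H-pyran-5-yl)acryloyl]spermidine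
Conditions: 7 (2.5 equiv), Pd(OAc)2 (10 mol %), Bu4NCl (2 equiv), NaOAc (4 equiv), DMF, 80 °C
Reagents that add atoms: none
Why: Twofold Heck reaction, in which zerovalent palladium formed from Pd(OAc)2 inserts into the alkenyl C5–Br bond of 7, syn-carbopalladation at the terminal carbon of each acrylamide and syn-β-hydride elimination give the E-alkenes, and the weak acetate base in the absence of any free amine should leave the pyrone rings intact.

Step 5
Reactants: 8 N4-Boc-N1,N8-bis[(E)-3-(2-oxo-2H-pyran-5-yl)acryloyl]spermidine; 9 1,1-dimethoxyethene
Product: 12 N4-Boc-N1,N8-bis[(E)-4-methoxycinnamoyl]spermidine, via twofold oxabicyclooctenone cycloadduct 10 (not isolated), via twofold dimethoxycyclohexadiene 11 (not isolated)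
Conditions: 9 (10 equiv), BHT (cat.), 1,4-dioxane, 100 °C, sealed tube
Reagents that add atoms: none
Why: Each 2-pyrone of 8 is an electron-poor cyclic diene (C3 to C6) and 9 an electron-rich dienophile, so an intermolecular inverse-electron-demand Diels–Alder reaction (probably asynchronous, the CH2 of 9 bonding to C6 ahead of the acetal carbon bonding to C3) should give the bridged lactone 10, which expels CO2 by retro-[4+2] to the dimethoxycyclohexadiene 11 and then loses methanol by 1,2-elimination, driven by aromatisation. The closest known reaction type is the conversion of coumalate esters, 2-pyrones with an acceptor at C5, into para-alkoxybenzoates by ketene acetals. Each of the two benzene rings is closed by intermolecular [4+2] annulation of four pyrone carbons onto the two alkene carbons of 9, forming the C6–CH2 and C3–C(OMe)2 bonds. No stereocentre is created in 12, since the bridgehead centres of 10 are erased on aromatisation and the E-alkenes are not involved. The step needs regioselectivity (oxygen para to the side chain) and chemoselectivity (pyrone diene in preference to the acrylamide): the first follows from polarity matching, because C6 is the acceptor terminus of both the lactone carbonyl and the C5 acrylamide while the CH2 of 9 is its nucleophilic end, so the acetal carbon lands on C3, para to C5; the second from the locked s-cis geometry of the pyrone diene, the irreversible loss of CO2 and the poor acceptor quality of a β-substituted secondary acrylamide.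

Step 6
Reactants: 12 N4-Boc-N1,N8-bis[(E)-4-methoxycinnamoyl]spermidine
Product: 13 N1,N8-bis[(E)-4-hydroxycinnamoyl]spermidine (N1,N8-bis(coumaroyl)spermidine)
Conditions: BBr3 (8 equiv), CH2Cl2, −78 °C → rt; then H2O, 0 °C; aq NaHCO3 to pH 8–9
Reagents that add atoms: none
Why: Lewis-acid ether cleavage, in which BBr3 binds each aryl methyl ether oxygen and bromide removes the methyl group by SN2 attack, the same reagent ionises the tert-butyl carbamate, and aqueous work-up hydrolyses the aryl borates and decarboxylates the carbamic acid without touching the E-alkenes or the amides.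

Compound list
1 | spermidine (N1-(3-aminopropyl)butane-1,4-diamine) | NCCCCNCCCN | starting material
2 | N1,N8-bis(trifluoroacetyl)spermidine | O=C(NCCCCNCCCNC(=O)C(F)(F)F)C(F)(F)F | intermediate
3 | N4-Boc-N1,N8-bis(trifluoroacetyl)spermidine | O=C(NCCCCN(C(=O)OC(C)(C)C)CCCNC(=O)C(F)(F)F)C(F)(F)F | intermediate
4 | N4-Boc-spermidine (tert-butyl (4-aminobutyl)(3-aminopropyl)carbamate) | NCCCCN(C(=O)OC(C)(C)C)CCCN | intermediate
5 | acryloyl chloride | C=CC(=O)Cl | starting material
6 | N4-Boc-N1,N8-bis(acryloyl)spermidine | C=CC(=O)NCCCCN(C(=O)OC(C)(C)C)CCCNC(=O)C=C | intermediate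
7 | 5-bromo-2H-pyran-2-one | O=c1ccc(Br)co1 | starting material
8 | N4-Boc-N1,N8-bis[(E)-3-(2-oxo-2H-pyran-5-yl)acryloyl]spermidine | O=c1ccc(/C=C/C(=O)NCCCCN(C(=O)OC(C)(C)C)CCCNC(=O)/C=C/c2ccc(=O)oc2)co1 | intermediate
9 | 1,1-dimethoxyethene | C=C(OC)OC | starting material
10 | N4-Boc-N1,N8-bis[(E)-3-(8,8-dimethoxy-3-oxo-2-oxabicyclo[2.2.2]oct-5-en-6-yl)acryloyl]spermidine (bridgehead carbons formed without control, mixture of stereoisomers) | COC1(OC)CC2OC(=O)C1C=C2/C=C/C(=O)NCCCCN(C(=O)OC(C)(C)C)CCCNC(=O)/C=C/C1=CC2C(=O)OC1CC2(OC)OC | intermediate
11 | N4-Boc-N1,N8-bis[(E)-3-(4,4-dimethoxycyclohexa-1,5-dien-1-yl)acryloyl]spermidine | COC1(OC)CC=C(/C=C/C(=O)NCCCCN(C(=O)OC(C)(C)C)CCCNC(=O)/C=C/C2=CCC(OC)(OC)C=C2)C=C1 | intermediate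
12 | N4-Boc-N1,N8-bis[(E)-4-methoxycinnamoyl]spermidine | COc1ccc(/C=C/C(=O)NCCCCN(C(=O)OC(C)(C)C)CCCNC(=O)/C=C/c2ccc(OC)cc2)cc1 | intermediate
13 | N1,N8-bis[(E)-4-hydroxycinnamoyl]spermidine (N1,N8-bis(coumaroyl)spermidine) | O=C(/C=C/c1ccc(O)cc1)NCCCCNCCCNC(=O)/C=C/c1ccc(O)cc1 | target

Total step count: 6
Longest linear sequence: 6 steps, from spermidine 1 to the target 13.

Steps most likely to fail

Step 5. The ketene acetal may bond to C6 and then close onto the acrylamide α-carbon instead of C3, it may oligomerise before it cycloadds, or the sequence may stall before methanol is lost. Fallback: setting out from 6, a twofold Heck arylation with 4-iodoanisole (Pd(OAc)2, Bu4NCl, NaOAc, DMF, 80 °C) would give 12 directly. Both arenes are then bought instead of built, and no compound outside the list is made (F0).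

Step 4. The pyrone ring may be opened by base, the bromopyrone may undergo a thermal Diels–Alder reaction with the acrylamide before palladium inserts, or the second coupling may remain incomplete. Fallback: setting out from 4 and 7, the C–C bond would be made by a Stille coupling under neutral conditions with the polarity reversed. Amide coupling of 4 with (E)-3-iodoacrylic acid (EDC hydrochloride, HOBt, CH2Cl2, 0 °C) would give N4-Boc-N1,N8-bis[(E)-3-iodoacryloyl]spermidine F1. Separately, 7 would be stannylated with Me3SnSnMe3 and Pd(PPh3)4 (1,4-dioxane, 80 °C) to 5-(trimethylstannyl)-2H-pyran-2-one F2. Coupling of F1 with F2 (Pd(PPh3)4, CuI, DMF, 40 °C) retains the alkene geometry and would come back to the route at 8.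

Step 6. Demethylation may be incomplete, HBr may add to or isomerise the electron-rich styrene-type alkenes, and the amphoteric product may be lost to boron complexes at work-up. Fallback: setting out from 12, the two unmasking events would be separated and the ether cleavage changed from Lewis-acid to nucleophilic. NaSEt in DMF at 110 °C (thiolate SN2 attack at the methyl groups, carbamate untouched) would give, after mildly acidic work-up, N4-Boc-N1,N8-bis[(E)-4-hydroxycinnamoyl]spermidine F3. Removal of the Boc group with CF3CO2H in CH2Cl2 at 0 °C and neutralisation would come back to the route at 13.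

Further compounds
F0 | step 5 | none | none
F1 | step 4 | N4-Boc-N1,N8-bis[(E)-3-iodoacryloyl]spermidine | I/C=C/C(=O)NCCCCN(C(=O)OC(C)(C)C)CCCNC(=O)/C=C/I
F2 | step 4 | 5-(trimethylstannyl)-2H-pyran-2-one | C[Sn](C)(C)c1ccc(=O)oc1
F3 | step 6 | N4-Boc-N1,N8-bis[(E)-4-hydroxycinnamoyl]spermidine | O=C(/C=C/c1ccc(O)cc1)NCCCCN(C(=O)OC(C)(C)C)CCCNC(=O)/C=C/c1ccc(O)cc1
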